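**Plan**

- Retrosynthesis: the six O‑benzyl bonds are cut first. Then C3–H goes back to a tertiary C3 carbinol, C1–H and C2–H to a C1=C2 indene, and the C8 carbonyl to a C8 methylene. The five‑membered ring is finally opened across C7a–C1 and C2–C3 into an ortho‑borylated benzophenone and a 1,3‑diarylpropyne.
- Enabling feature: C3 sits on C3a, which is ortho and para to the ring A oxygens on C4 and C6, so C3 can be carried as a diaryl ketone. C7a is meta to both oxygens and out of reach of electrophilic substitution, so it carries boron, and an aryl/benzyl alkyne supplies C1–C2.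
- Forward: all four benzene rings are bought. The only ring made is the five‑membered ring, closed in the rhodium [3+2] annulation. C8 is then oxidised, C1=C2 hydrogenated, C3 deoxygenated and the phenols freed.
- Stereochemistry: C3 is set as the (R)‑carbinol by the chiral diene on rhodium. Its hydroxyl steers syn‑hydrogenation of C1=C2, and hydride then replaces the hydroxyl on the same face, anti to the C2 aryl group. The target SMILES decodes to the all‑cis (1R,2R,3R) triad, which is what this sequence gives.

Key step: step 7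

Locants follow the target: C1 carries the aroyl group (carbonyl carbon C8), C2 the 4‑oxygenated phenyl ring, C3 the 3,5‑dioxygenated phenyl ring; ring A is C3a–C4(O)–C5–C6(O)–C7–C7a.

Assumption: the sense of induction of a chiral diene at this diaryl ketone cannot be predicted with certainty; the route is written for the diene enantiomer giving the (R)‑carbinol, and that enantiomer is chosen by a trial run.

**Route**

Step 1
Reactants: 1 1-bromo-3,5-bis(benzyloxy)benzene
Product: 3 2,4-bis(benzyloxy)-6-bromobenzaldehyde, via iminium chloride 2 (not isolated)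
Conditions: POCl3, DMF, 0 → 90 °C; then H2O
Reagents that add atoms: N,N-dimethylformamide, CN(C)C=O (formyl carbon); water, O (carbonyl oxygen)
Why: Vilsmeier–Haack formylation; the chloroiminium ion should attack the position ortho to one benzyloxy group and para to the other, next to bromine, because the site between the two ethers is more crowded, so the formyl carbon (future C3) lies between C–O (future C4) and C–Br (future C7a), and water hydrolyses the iminium salt.

Step 2
Reactants: 1 1-bromo-3,5-bis(benzyloxy)benzene; 3 2,4-bis(benzyloxy)-6-bromobenzaldehyde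
Product: 5 rac-[2,4-bis(benzyloxy)-6-bromophenyl][3,5-bis(benzyloxy)phenyl]methanol, via arylmagnesium bromide 4 (not isolated)
Conditions: Mg, THF, reflux; then 3, THF, 0 °C → rt; then H2O
Reagents that add atoms: none
Why: Grignard formation from a second portion of 1 and 1,2‑addition to the aldehyde should give the benzhydrol, whose stereocentre is removed by oxidation in the next step.

Step 3
Reactants: 5 rac-[2,4-bis(benzyloxy)-6-bromophenyl][3,5-bis(benzyloxy)phenyl]methanol
Product: 6 [2,4-bis(benzyloxy)-6-bromophenyl][3,5-bis(benzyloxy)phenyl]methanone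
Conditions: Dess–Martin periodinane, CH2Cl2, rt
Reagents that add atoms: none
Why: Dess–Martin oxidation of a secondary bis‑benzylic alcohol to the diaryl ketone is reliable even with two ortho substituents and leaves the aryl bromide and benzyl ethers untouched.

Step 4
Reactants: 6 [2,4-bis(benzyloxy)-6-bromophenyl][3,5-bis(benzyloxy)phenyl]methanone
Product: 7 [2,4-bis(benzyloxy)-6-(4,4,5,5-tetramethyl-1,3,2-dioxaborolan-2-yl)phenyl][3,5-bis(benzyloxy)phenyl]methanone
Conditions: B2pin2, PdCl2(dppf) (5 mol%), KOAc, 1,4-dioxane, 90 °C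
Reagents that add atoms: bis(pinacolato)diboron, CC1(C)OB(OC1(C)C)B1OC(C)(C)C(C)(C)O1
Why: Miyaura borylation; oxidative addition of zerovalent palladium into the C–Br bond activated by the ortho carbonyl, acetate‑assisted transmetalation with B2pin2 and reductive elimination should place boron on C7a, the ring A carbon meta to both oxygens.

Step 5
Reactants: 8 1-(benzyloxy)-4-bromobenzene; 9 methoxyallene
Product: 11 1-(benzyloxy)-4-(prop-2-yn-1-yl)benzene, via arylmagnesium bromide 10 (not isolated)
Conditions: Mg, THF, reflux; then 9, CuBr (5 mol%), THF/Et2O, −20 °C → rt; then H2O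
Reagents that add atoms: none
Why: Copper‑catalysed SN2' substitution of methoxyallene by an aryl Grignard reagent (attack at the CH2 terminus, loss of methoxide) should give the propargyl arene directly and avoid the allene that propargyl halides tend to give.

Step 6
Reactants: 11 1-(benzyloxy)-4-(prop-2-yn-1-yl)benzene; 12 1-(benzyloxy)-4-iodobenzene
Product: 13 1,3-bis[4-(benzyloxy)phenyl]prop-1-yne
Conditions: PdCl2(PPh3)2 (2 mol%), CuI (4 mol%), Et3N, THF, rt, degassed
Reagents that add atoms: none
Why: Sonogashira coupling of the terminal alkyne with the aryl iodide runs at room temperature, mild enough to keep the benzylic–propargylic CH2 from isomerising to the allene.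

Step 7
Reactants: 7 the ortho‑boryl benzophenone; 13 1,3-bis[4-(benzyloxy)phenyl]prop-1-yne
Product: 14 (1R)-5,7-bis(benzyloxy)-3-[4-(benzyloxy)benzyl]-1-[3,5-bis(benzyloxy)phenyl]-2-[4-(benzyloxy)phenyl]-1H-inden-1-ol (carbinol carbon = C3 of the target, double bond C1=C2, benzyl group on C1)
Conditions: [RhCl(C2H4)2]2 (2.5 mol%), 2,5-diphenylbicyclo[2.2.2]octa-2,5-diene (5.5 mol%; the antipode that leads to the (R)‑carbinol), KOH (0.3 equiv), 1,4-dioxane/H2O (10:1 v/v), 60 °C
Reagents that add atoms: none
Why: The hydroxo–diene complex of monovalent rhodium takes the aryl group from boron at C7a, and the arylrhodium adds syn across the alkyne of 13 so that ring A bonds to the benzyl‑bearing carbon (C1) and rhodium sits on the aryl‑bearing carbon (C2), the usual regiochemistry for aryl–alkyl alkynes. The cis alkenylrhodium then adds to the neighbouring diaryl ketone and water releases the tertiary alkoxide and regenerates Rh–OH; this is the known rhodium‑catalysed [3+2] annulation of 2‑acylarylboron reagents with internal alkynes to 1H‑inden‑1‑ols. The five‑membered ring closes by intramolecular 1,2‑addition of C2–Rh to the C3 carbonyl, a 5‑exo‑trig attack on C=O. The one new stereocentre, C3, is set in that addition by the C2‑symmetric diene on rhodium, which selects the ketone face. Two selectivities are needed: the insertion regiochemistry, secured by the aryl/alkyl difference of the alkyne termini, and reaction at ring A and not at the 3,5‑bis(benzyloxy)phenyl ring, secured by the position of boron. Substoichiometric base and moderate temperature should keep the propargylic CH2 of 13 from isomerising.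

Step 8
Reactants: 14 the (R)‑indenol
Product: 16 {(1R)-5,7-bis(benzyloxy)-1-[3,5-bis(benzyloxy)phenyl]-2-[4-(benzyloxy)phenyl]-1-hydroxy-1H-inden-3-yl}[4-(benzyloxy)phenyl]methanone, via C8 carbinol 15 (not isolated)
Conditions: DDQ (2.5 equiv), CH2Cl2/H2O (10:1 v/v), 0 °C → rt
Reagents that add atoms: water, O
Why: DDQ oxidation of an activated methylene in wet solvent; hydride is abstracted from C8, the only C–H that is both allylic to C1=C2 and benzylic to a 4‑alkoxyphenyl ring, water captures the 1,3‑diarylallyl cation at its less hindered C8 terminus, and a second equivalent oxidises the carbinol to the ketone, while the tertiary indenol resists ionisation (antiaromatic indenyl cation) and phenyl benzyl ethers are inert to DDQ.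

Step 9
Reactants: 16 the C8 ketone (enone)
Product: 17 {(1R,2R,3S)-4,6-bis(benzyloxy)-3-[3,5-bis(benzyloxy)phenyl]-2-[4-(benzyloxy)phenyl]-3-hydroxy-2,3-dihydro-1H-inden-1-yl}[4-(benzyloxy)phenyl]methanone
Conditions: H2 (1–5 atm), [Ir(cod)(PCy3)(py)]PF6 (10 mol%), CH2Cl2, rt
Reagents that add atoms: none
Why: Hydroxyl‑directed homogeneous hydrogenation; the cationic iridium binds the allylic C3 hydroxyl and delivers both hydrogens to C1=C2 from the hydroxyl face, which is also the face away from the C3 aryl ring, so the C1 aroyl and C2 aryl groups come out cis to each other and to the C3 aryl ring, and benzyl ethers and the aryl ketone are not reduced by this catalyst.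

Step 10
Reactants: 17 the saturated C3 carbinol
Product: 18 {(1R,2R,3R)-4,6-bis(benzyloxy)-3-[3,5-bis(benzyloxy)phenyl]-2-[4-(benzyloxy)phenyl]-2,3-dihydro-1H-inden-1-yl}[4-(benzyloxy)phenyl]methanone
Conditions: Et3SiH (5 equiv), CF3CO2H (10 equiv), CH2Cl2, −40 → 0 °C
Reagents that add atoms: none
Why: Ionic hydrogenation (Kursanov–Parnes reduction); acid ionises the tertiary carbinol to a C3 cation stabilised by the ortho (C4) and para (C6) oxygens of ring A, and Et3SiH should deliver hydride to the face opposite the C2 aryl and C1 aroyl groups, so hydrogen replaces hydroxyl with retention and the all‑cis triad results, while the low temperature keeps the ketone unreduced and C1 from enolising.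

Step 11
Reactants: 18 hexa‑O‑benzyl derivative of the target
Product: 19 [(1R,2R,3R)-3-(3,5-dihydroxyphenyl)-4,6-dihydroxy-2-(4-hydroxyphenyl)-2,3-dihydro-1H-inden-1-yl](4-hydroxyphenyl)methanone
Conditions: H2 (1 atm), Pd/C (10 wt%), THF/MeOH, rt, stopped at six equivalents of H2
Reagents that add atoms: none
Why: Hydrogenolysis of the six aryl benzyl ethers over palladium on carbon under neutral conditions is faster than reduction of the electron‑rich aryl ketone and should not disturb the C1 stereocentre next to the carbonyl.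

**Compound list**

1 | 1-bromo-3,5-bis(benzyloxy)benzene | Brc1cc(OCc2ccccc2)cc(OCc2ccccc2)c1 | starting material
2 | N-{[2,4-bis(benzyloxy)-6-bromophenyl]methylidene}-N-methylmethanaminium chloride | C[N+](C)=Cc1c(Br)cc(OCc2ccccc2)cc1OCc1ccccc1.[Cl-] | intermediate (not isolated)
3 | 2,4-bis(benzyloxy)-6-bromobenzaldehyde | O=Cc1c(Br)cc(OCc2ccccc2)cc1OCc1ccccc1 | intermediate
4 | [3,5-bis(benzyloxy)phenyl]magnesium bromide | Br[Mg]c1cc(OCc2ccccc2)cc(OCc2ccccc2)c1 | intermediate (not isolated)
5 | rac-[2,4-bis(benzyloxy)-6-bromophenyl][3,5-bis(benzyloxy)phenyl]methanol | OC(c1cc(OCc2ccccc2)cc(OCc2ccccc2)c1)c1c(Br)cc(OCc2ccccc2)cc1OCc1ccccc1 | intermediate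
6 | [2,4-bis(benzyloxy)-6-bromophenyl][3,5-bis(benzyloxy)phenyl]methanone | O=C(c1cc(OCc2ccccc2)cc(OCc2ccccc2)c1)c1c(Br)cc(OCc2ccccc2)cc1OCc1ccccc1 | intermediate
7 | [2,4-bis(benzyloxy)-6-(4,4,5,5-tetramethyl-1,3,2-dioxaborolan-2-yl)phenyl][3,5-bis(benzyloxy)phenyl]methanone | O=C(c1cc(OCc2ccccc2)cc(OCc2ccccc2)c1)c1c(OCc2ccccc2)cc(OCc2ccccc2)cc1B1OC(C)(C)C(C)(C)O1 | intermediate (key-step precursor)
8 | 1-(benzyloxy)-4-bromobenzene | Brc1ccc(OCc2ccccc2)cc1 | starting material
9 | methoxyallene (1-methoxypropa-1,2-diene) | COC=C=C | starting material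
10 | [4-(benzyloxy)phenyl]magnesium bromide | Br[Mg]c1ccc(OCc2ccccc2)cc1 | intermediate (not isolated)
11 | 1-(benzyloxy)-4-(prop-2-yn-1-yl)benzene | C#CCc1ccc(OCc2ccccc2)cc1 | intermediate
12 | 1-(benzyloxy)-4-iodobenzene | Ic1ccc(OCc2ccccc2)cc1 | starting material
13 | 1,3-bis[4-(benzyloxy)phenyl]prop-1-yne | C(C#Cc1ccc(OCc2ccccc2)cc1)c1ccc(OCc2ccccc2)cc1 | intermediate (key-step precursor)
14 | (1R)-5,7-bis(benzyloxy)-3-[4-(benzyloxy)benzyl]-1-[3,5-bis(benzyloxy)phenyl]-2-[4-(benzyloxy)phenyl]-1H-inden-1-ol | C(c1ccc(OCc2ccccc2)cc1)C=1c2cc(OCc3ccccc3)cc(OCc3ccccc3)c2[C@@](O)(c2cc(OCc3ccccc3)cc(OCc3ccccc3)c2)C=1c1ccc(OCc2ccccc2)cc1 | intermediate (key-step product)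
15 | (1R)-5,7-bis(benzyloxy)-1-[3,5-bis(benzyloxy)phenyl]-2-[4-(benzyloxy)phenyl]-3-{[4-(benzyloxy)phenyl](hydroxy)methyl}-1H-inden-1-ol, both C8 epimers | OC(c1ccc(OCc2ccccc2)cc1)C=1c2cc(OCc3ccccc3)cc(OCc3ccccc3)c2[C@@](O)(c2cc(OCc3ccccc3)cc(OCc3ccccc3)c2)C=1c1ccc(OCc2ccccc2)cc1 | intermediate (not isolated)
16 | {(1R)-5,7-bis(benzyloxy)-1-[3,5-bis(benzyloxy)phenyl]-2-[4-(benzyloxy)phenyl]-1-hydroxy-1H-inden-3-yl}[4-(benzyloxy)phenyl]methanone | O=C(c1ccc(OCc2ccccc2)cc1)C=1c2cc(OCc3ccccc3)cc(OCc3ccccc3)c2[C@@](O)(c2cc(OCc3ccccc3)cc(OCc3ccccc3)c2)C=1c1ccc(OCc2ccccc2)cc1 | intermediate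
17 | {(1R,2R,3S)-4,6-bis(benzyloxy)-3-[3,5-bis(benzyloxy)phenyl]-2-[4-(benzyloxy)phenyl]-3-hydroxy-2,3-dihydro-1H-inden-1-yl}[4-(benzyloxy)phenyl]methanone (H on C1 and C2 on the hydroxyl face) | O=C(c1ccc(OCc2ccccc2)cc1)[C@H]1c2cc(OCc3ccccc3)cc(OCc3ccccc3)c2[C@@](O)(c2cc(OCc3ccccc3)cc(OCc3ccccc3)c2)[C@H]1c1ccc(OCc2ccccc2)cc1 | intermediate
18 | {(1R,2R,3R)-4,6-bis(benzyloxy)-3-[3,5-bis(benzyloxy)phenyl]-2-[4-(benzyloxy)phenyl]-2,3-dihydro-1H-inden-1-yl}[4-(benzyloxy)phenyl]methanone (all-cis) | O=C(c1ccc(OCc2ccccc2)cc1)[C@H]1c2cc(OCc3ccccc3)cc(OCc3ccccc3)c2[C@@H](c2cc(OCc3ccccc3)cc(OCc3ccccc3)c2)[C@H]1c1ccc(OCc2ccccc2)cc1 | intermediate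
19 | [(1R,2R,3R)-3-(3,5-dihydroxyphenyl)-4,6-dihydroxy-2-(4-hydroxyphenyl)-2,3-dihydro-1H-inden-1-yl](4-hydroxyphenyl)methanone | O=C(c1ccc(O)cc1)[C@H]1c2cc(O)cc(O)c2[C@@H](c2cc(O)cc(O)c2)[C@H]1c1ccc(O)cc1 | target

**Step count**

Total: 11 steps. Longest linear sequence: 9 steps (steps 1–4, then 7–11); the alkyne branch (steps 5–6) joins at step 7.

**Steps most likely to fail**

Step 7. The alkenylrhodium may add only slowly to the crowded, electron‑rich diaryl ketone, so that protonolysis of the C–Rh bond or protodeboronation overtakes ring closure; the ketone face may also be selected imperfectly. The fallback leaves boron out and sets out from bromo ketone 6 and alkyne 13. A nickel‑catalysed reductive carbocyclisation of the ortho‑bromoaryl ketone with the alkyne (NiBr2(dppe) cat., Zn, MeCN, 80 °C, aqueous work‑up) forms the same two bonds with the same regiochemistry and should give the racemic indenol F1. This is separated by preparative HPLC on a chiral stationary phase, and the (R)‑enantiomer re‑enters the route as 14.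

Step 8. The 1,3‑diarylallyl cation may be captured at the ring terminus C2, or the C3 aryl group may shift to C2 in a semipinacol rearrangement; the oxidation may also stall at the carbinol. The fallback carries the C8 oxygen in the alkyne and sets out from boronate 7.
- Purchased 1-(benzyloxy)-4-ethynylbenzene (C#Cc1ccc(OCc2ccccc2)cc1) is deprotonated with n‑BuLi (THF, −78 °C) to lithium [4-(benzyloxy)phenyl]ethynide F2.
- F2 adds to purchased 4-(benzyloxy)benzaldehyde (O=Cc1ccc(OCc2ccccc2)cc1) to give rac-1,3-bis[4-(benzyloxy)phenyl]prop-2-yn-1-ol F3.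
- TBSCl and imidazole in DMF convert it into the silyl ether F4.
- Annulation of F4 with 7 under the conditions of step 7 should give the C8‑silyloxy indenol F5 as both C8 epimers with the same (R)‑carbinol; rhodium on C2 has no β‑oxygen to eliminate.
- TBAF in THF frees the diol, which is compound 15 (now isolated), and MnO2 in CH2Cl2 oxidises only the secondary allylic–benzylic carbinol, returning to the route at 16.

Step 9. The iridium catalyst may fail to engage the tetrasubstituted enone flanked by three aryl groups, or acid formed from the catalyst may ionise the product carbinol. The fallback sets out from 16 and relies on steric control on a surface. Hydrogenation over Pd/C (H2, 5 atm, EtOAc/MeOH) should remove the six benzyl groups and saturate C1=C2 from the hydroxyl face, since the C3 aryl ring shields the other, giving the pentaphenol carbinol F6. Et3SiH and CF3CO2H in MeCN at 0 °C then reduce the C3 cation (a protonated para‑quinone methide of ring A) from the face anti to the C2 aryl group, returning to the route at 19.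

**Further compounds**

F1 | step 7 | rac-5,7-bis(benzyloxy)-3-[4-(benzyloxy)benzyl]-1-[3,5-bis(benzyloxy)phenyl]-2-[4-(benzyloxy)phenyl]-1H-inden-1-ol | C(c1ccc(OCc2ccccc2)cc1)C=1c2cc(OCc3ccccc3)cc(OCc3ccccc3)c2C(O)(c2cc(OCc3ccccc3)cc(OCc3ccccc3)c2)C=1c1ccc(OCc2ccccc2)cc1
F2 | step 8 | lithium [4-(benzyloxy)phenyl]ethynide | [Li]C#Cc1ccc(OCc2ccccc2)cc1
F3 | step 8 | rac-1,3-bis[4-(benzyloxy)phenyl]prop-2-yn-1-ol | OC(C#Cc1ccc(OCc2ccccc2)cc1)c1ccc(OCc2ccccc2)cc1
F4 | step 8 | rac-{1,3-bis[4-(benzyloxy)phenyl]prop-2-yn-1-yl}oxy(tert-butyl)dimethylsilane | CC(C)(C)[Si](C)(C)OC(C#Cc1ccc(OCc2ccccc2)cc1)c1ccc(OCc2ccccc2)cc1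
F5 | step 8 | (1R)-5,7-bis(benzyloxy)-1-[3,5-bis(benzyloxy)phenyl]-2-[4-(benzyloxy)phenyl]-3-{[4-(benzyloxy)phenyl][(tert-butyldimethylsilyl)oxy]methyl}-1H-inden-1-ol, both C8 epimers | CC(C)(C)[Si](C)(C)OC(c1ccc(OCc2ccccc2)cc1)C=1c2cc(OCc3ccccc3)cc(OCc3ccccc3)c2[C@@](O)(c2cc(OCc3ccccc3)cc(OCc3ccccc3)c2)C=1c1ccc(OCc2ccccc2)cc1
F6 | step 9 | [(1R,2R,3S)-3-(3,5-dihydroxyphenyl)-3,4,6-trihydroxy-2-(4-hydroxyphenyl)-2,3-dihydro-1H-inden-1-yl](4-hydroxyphenyl)methanone | O=C(c1ccc(O)cc1)[C@H]1c2cc(O)cc(O)c2[C@@](O)(c2cc(O)cc(O)c2)[C@H]1c1ccc(O)cc1
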